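**Retrosynthetic overview**
1. Target ⇒ two molecules of (S)-α-herbertenol. The two missing aryl C–O bonds are made last by ortho-oxygenation to the o-quinone, whose quinone methide tautomer is captured by the catechol to give the CH2 link.
2. (S)-α-Herbertenol ⇒ (S)-2-(1,2-dimethylcyclopent-2-enyl)-4-methylphenol; the gem-dimethyl carbon comes from cyclopropanation and hydrogenolysis.
3. That phenol ⇒ (R)-2,3-dimethylcyclopent-2-enyl p-tolyl ether; an aromatic Claisen shift relays the C–O stereocentre to the quaternary carbon.
4. Ether ⇒ p-cresol + (S)-2,3-dimethylcyclopent-2-en-1-ol (Mitsunobu C–O bond, inversion) ⇐ CBS reduction of 2,3-dimethylcyclopent-2-en-1-one.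
5. Ring order: the arene and cyclopentane rings are bought; the only ring made is a transient cyclopropane (step 4), opened again in step 5.

Assumption: both quaternary centres of the target are read as (S) from the SMILES, and 2,3-dimethylcyclopent-2-en-1-one and p-cresol are taken as cheap commercial materials.

Numbering used in the text for the aryl rings: C1 and C2 carry oxygen (C2 next to the cyclopentyl), C3 carries the cyclopentyl, C5 the methyl (or the bridging CH2), C4 and C6 are CH. Ring A is the ring that keeps its methyl; ring B is the ring whose methyl becomes the bridge.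

**Route**

Step 1
Reactants: 1 2,3-dimethylcyclopent-2-en-1-one
Product: 2 (S)-2,3-dimethylcyclopent-2-en-1-ol
Conditions: (R)-Me-CBS [(R)-1-methyl-3,3-diphenyltetrahydro-1H,3H-pyrrolo[1,2-c][1,3,2]oxazaborole] (10 mol %), BH3·SMe2 (0.7 equiv), THF, −20 °C; MeOH, then aq. NH4Cl
Reagents that add atoms: none
Why: Corey–Bakshi–Shibata reduction, in which the α-methylated alkenyl arm acts as the large group and CH2 as the small one, so the (R)-catalyst delivers hydride to give the (S)-allylic alcohol.

Step 2
Reactants: 2 (S)-2,3-dimethylcyclopent-2-en-1-ol; 3 p-cresol (4-methylphenol)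
Product: 4 1-{[(1R)-2,3-dimethylcyclopent-2-en-1-yl]oxy}-4-methylbenzene
Conditions: PPh3 (1.3 equiv), DIAD (diisopropyl azodicarboxylate, 1.3 equiv), toluene, −20 → 0 °C
Reagents that add atoms: none
Why: Mitsunobu etherification, in which the phenol displaces the phosphonium-activated hydroxyl in an SN2 step, so the C–O bond forms with inversion and the (S) carbinol becomes the (R) aryl ether.

Step 3
Reactants: 4 1-{[(1R)-2,3-dimethylcyclopent-2-en-1-yl]oxy}-4-methylbenzene
Product: 6 2-[(1S)-1,2-dimethylcyclopent-2-en-1-yl]-4-methylphenol, via ortho-dienone 5 (not isolated)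
Conditions: PhNEt2, 185 °C, sealed tube, argon, 14 h
Reagents that add atoms: none
Why: Aromatic Claisen rearrangement ([3,3]-sigmatropic), where the ring forces a suprafacial shift so the aryl–C bond forms on the face that carried the C–O bond and (R)-4 gives the (S) quaternary centre; dienone 5 enolises to 6, the para position is blocked by methyl, and the amine solvent suppresses ionisation and acid-catalysed ring closure of the phenol onto the alkene.

Step 4
Reactants: 6 2-[(1S)-1,2-dimethylcyclopent-2-en-1-yl]-4-methylphenol
Product: 7 2-[(1R,2S,5S)-1,2-dimethylbicyclo[3.1.0]hexan-2-yl]-4-methylphenol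
Conditions: Et2Zn (4 equiv), CH2I2 (8 equiv), CH2Cl2, 0 → 23 °C
Reagents that add atoms: diiodomethane, ICI
Why: Simmons–Smith cyclopropanation (Furukawa variant) of the electron-rich trisubstituted alkene with excess carbenoid; 7 is drawn with the new CH2 on the aryl-bearing face (hydroxyl-directed delivery), but either face isomer gives the same product in step 5 and the quaternary centre is untouched.

Step 5
Reactants: 7 2-[(1R,2S,5S)-1,2-dimethylbicyclo[3.1.0]hexan-2-yl]-4-methylphenol
Product: 8 4-methyl-2-[(1S)-1,2,2-trimethylcyclopentyl]phenol ((S)-α-herbertenol)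
Conditions: H2 (1 atm), PtO2 (10 mol %), AcOH, 23 °C
Reagents that add atoms: none
Why: Catalytic hydrogenolysis of the cyclopropane at its least substituted CH–CH2 bond turns the bridging CH2 into the second methyl on the neighbouring carbon (gem-dimethyl) and the former bridgehead CH into ring CH2, with no bond to the stereocentre broken.

Step 6
Reactants: 8 4-methyl-2-[(1S)-1,2,2-trimethylcyclopentyl]phenol (two molecules)
Product: 12 target CNP0137546.1 [3-{[3,4-dihydroxy-5-((1S)-1,2,2-trimethylcyclopentyl)phenyl]methyl}-4-methyl-6-[(1S)-1,2,2-trimethylcyclopentyl]benzene-1,2-diol], via o-quinone 9 (not isolated), via herbertenediol 10 (not isolated), via quinone methide 11 (not isolated)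
Conditions: IBX (2-iodoxybenzoic acid, 1.05 equiv), DMF, 23 °C, 1 h; L-ascorbic acid (0.6 equiv), 15 min; dilute with (CF3)2CHOH, CF3CO2H (0.2 equiv), 40 °C, argon
Reagents that add atoms: 2-iodoxybenzoic acid (IBX), O=C1OI(=O)(O)c2ccccc12
Why: Proposed new method: IBX (pentavalent iodine) binds the phenol oxygen and transfers oxygen to the only free ortho carbon, forming the two new aryl C–O bonds as o-quinone 9; ascorbic acid then reduces 0.6 equiv of 9 to catechol 10, and acid tautomerises the remaining 9 (its C5 methyl is vinylogous to the C1 carbonyl) to the 2-hydroxy-p-quinone methide 11, whose open exocyclic CH2 is attacked in a Friedel–Crafts manner by C6 of 10 (ortho to the C1 hydroxyl; C4 is shielded between cyclopentyl and methyl, and ring addition to 9 would need a tetra-ortho-substituted biaryl), so after the oxygenation the coupling is redox-neutral and no stereocentre is touched; the closest known reaction types are the IBX ortho-oxidation of phenols to o-quinones and the acid-catalysed Friedel–Crafts arylation of p-quinone methides, and their merger into an oxygenative, unsymmetrical methylene-bridged dimerisation of a p-cresol is new.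

**Compound list**
1 | 2,3-dimethylcyclopent-2-en-1-one | CC1=C(C)C(=O)CC1 | starting material
2 | (S)-2,3-dimethylcyclopent-2-en-1-ol | O[C@H]1CCC(C)=C1C | intermediate
3 | p-cresol (4-methylphenol) | Cc1ccc(O)cc1 | starting material
4 | 1-{[(1R)-2,3-dimethylcyclopent-2-en-1-yl]oxy}-4-methylbenzene | Cc1ccc(O[C@@H]2CCC(C)=C2C)cc1 | intermediate
5 | ortho-dienone, 6-[(1R)-1,2-dimethylcyclopent-2-en-1-yl]-4-methylcyclohexa-2,4-dien-1-one (same spatial arrangement at the quaternary carbon as in 6, the letter changes only because the neighbouring ring carbon is sp3; ring CH centre undefined and lost on enolisation) | O=C1C=CC(C)=CC1[C@@]2(C)CCC=C2C | intermediate (not isolated)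
6 | 2-[(1S)-1,2-dimethylcyclopent-2-en-1-yl]-4-methylphenol | Cc1ccc(O)c([C@@]2(C)CCC=C2C)c1 | intermediate
7 | 2-[(1R,2S,5S)-1,2-dimethylbicyclo[3.1.0]hexan-2-yl]-4-methylphenol (cis-fused, cyclopropane CH2 on the aryl face) | Cc1ccc(O)c([C@@]2(C)CC[C@H]3C[C@@]23C)c1 | intermediate
8 | 4-methyl-2-[(1S)-1,2,2-trimethylcyclopentyl]phenol ((S)-α-herbertenol) | Cc1ccc(O)c([C@@]2(C)CCCC2(C)C)c1 | intermediate
9 | o-quinone, 5-methyl-3-[(1S)-1,2,2-trimethylcyclopentyl]cyclohexa-3,5-diene-1,2-dione | CC1=CC(=O)C(=O)C([C@@]2(C)CCCC2(C)C)=C1 | intermediate (not isolated)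
10 | (S)-herbertenediol, 5-methyl-3-[(1S)-1,2,2-trimethylcyclopentyl]benzene-1,2-diol | Cc1cc(O)c(O)c([C@@]2(C)CCCC2(C)C)c1 | intermediate (not isolated)
11 | quinone methide, 2-hydroxy-4-methylidene-6-[(1S)-1,2,2-trimethylcyclopentyl]cyclohexa-2,5-dien-1-one | C=C1C=C(O)C(=O)C([C@@]2(C)CCCC2(C)C)=C1 | intermediate (not isolated)
12 | 3-{[3,4-dihydroxy-5-((1S)-1,2,2-trimethylcyclopentyl)phenyl]methyl}-4-methyl-6-[(1S)-1,2,2-trimethylcyclopentyl]benzene-1,2-diol (CNP0137546.1) | Cc1cc([C@@]2(C)CCCC2(C)C)c(O)c(O)c1Cc1cc(O)c(O)c([C@@]2(C)CCCC2(C)C)c1 | target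

**Step count and risks**
Total steps: 6. Longest linear sequence: 6 (1 → 2 → 4 → 6 → 7 → 8 → 12).

Step 6 (proposed new step). Risks are redox exchange between product and 9, a second alkylation at C6 of ring B, and biaryl formation. The catechol is kept in excess (left-over 10 is recovered), and because both halves come from one batch of 8, small ee losses end up mostly in a separable diastereomer. Fallback with known chemistry, setting out from 8: IBX in DMF followed by aqueous Na2S2O4 gives isolated (S)-herbertenediol 10 (standard phenol-to-catechol protocol). One half is acetylated (Ac2O, pyridine) to (S)-herbertenediol diacetate F1. Benzylic bromination (NBS, AIBN, PhCF3, 80 °C) gives the benzylic bromide F2. F2 alkylates C6 of free 10 (2 equiv) in (CF3)2CHOH at 40 °C (Friedel–Crafts benzylation) to give the ring B diacetate of the target F3. K2CO3 in MeOH at 0 °C under argon removes the acetates, and the fallback comes back to the route at 12.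

Step 3 (Claisen shift to a quaternary carbon). Risks are loss of p-cresol by elimination to the diene and partial ionisation with loss of ee. Fallback, setting out from p-cresol 3: commercial 2,2-dimethylcyclopentanone and MeMgBr (THF, 0 °C) give racemic 1,2,2-trimethylcyclopentan-1-ol F4. Acid-catalysed ortho-alkylation of 3 with F4 (CH3SO3H, CH2Cl2, 0 → 23 °C; the tertiary cation can only shift a methyl degenerately, and the para position is blocked) gives racemic α-herbertenol F5. Preparative SFC on a chiral stationary phase delivers the (S)-enantiomer and leaves (R)-α-herbertenol F6. The fallback comes back to the route at 8.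

Step 2 (Mitsunobu on a cation-prone allylic alcohol). Risks are SN1 or SN2′ pathways that erode ee, and elimination. Fallback, setting out from enone 1: reduction with the (S)-configured CBS catalyst and BH3·SMe2 gives (R)-2,3-dimethylcyclopent-2-en-1-ol F7. The same ether is then made by an Ullmann-type C(aryl)–O coupling with 4-iodotoluene (CuI, 3,4,7,8-tetramethyl-1,10-phenanthroline, Cs2CO3, toluene, 80 °C). The carbinol C–O bond is never broken, so (R)-F7 gives (R)-configured ether with retention, and the fallback comes back to the route at 4.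

**Further compounds**
F1 | step 6 | 5-methyl-3-[(1S)-1,2,2-trimethylcyclopentyl]-1,2-phenylene diacetate | Cc1cc(OC(C)=O)c(OC(C)=O)c([C@@]2(C)CCCC2(C)C)c1
F2 | step 6 | 5-(bromomethyl)-3-[(1S)-1,2,2-trimethylcyclopentyl]-1,2-phenylene diacetate | BrCc1cc(OC(C)=O)c(OC(C)=O)c([C@@]2(C)CCCC2(C)C)c1
F3 | step 6 | 5-{[2,3-dihydroxy-6-methyl-4-((1S)-1,2,2-trimethylcyclopentyl)phenyl]methyl}-3-[(1S)-1,2,2-trimethylcyclopentyl]-1,2-phenylene diacetate | Cc1cc([C@@]2(C)CCCC2(C)C)c(O)c(O)c1Cc1cc(OC(C)=O)c(OC(C)=O)c([C@@]2(C)CCCC2(C)C)c1
F4 | step 3 | racemic 1,2,2-trimethylcyclopentan-1-ol | CC1(O)CCCC1(C)C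
F5 | step 3 | racemic 4-methyl-2-(1,2,2-trimethylcyclopentyl)phenol | Cc1ccc(O)c(C2(C)CCCC2(C)C)c1
F6 | step 3 | 4-methyl-2-[(1R)-1,2,2-trimethylcyclopentyl]phenol | Cc1ccc(O)c([C@]2(C)CCCC2(C)C)c1
F7 | step 2 | (R)-2,3-dimethylcyclopent-2-en-1-ol | O[C@@H]1CCC(C)=C1C
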